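## Retrosynthetic overview

1. Numbering used throughout: ring C15(OAc)–C1H2–C2H(Me)–C3H(OBz)–C4H; on C4 the enal C5=C6(Me)–C7HO; on C15 the chain C14H(OAc)–C13H(Me)–C12=C11–C10Me2–C9(=O)–C8H3.
2. Endgame: C7 enal by SeO2 oxidation after shifting a methallyl double bond into C5=C6; the esters by acylation of the C14/C15 diol and of C3–OH.
3. C14–C15 bond: a sparteine-generated α-lithio carbamate of the C8–C14 chain (Roche ester plus a C9-ketal aldehyde, Julia–Kocienski at C11=C12) adds to the C15 ketone.
4. C15 ketone: Me2CuLi at C2 of the cis-3-silyloxy-4-methallyl enone, itself obtained from the trans enone by lipase resolution and Mitsunobu inversion at C3.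
5. Feature: the only ring (C15, C1, C2, C3, C4) is a masked 4-hydroxy-5-alkylcyclopent-2-enone (C15 carbonyl, C1=C2 alkene, C3 carbinol, C4 alkylated carbon); it is closed at C3–C4 by oxa-Piancatelli rearrangement of a furfural-derived 2-furyl carbinol.

Key step: step 2

Assumption: the lipase is taken to acylate the (4R,5S)-alcohol faster (Kazlauskas rule with the alkylated ring carbon as the large group, as for trans-2-substituted cycloalkanols); if the sense were reversed, alcohol 7 would be the unreacted component of step 3 and step 4 would fall away.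

## Route

Step 1
Reactants: 1 furfural; 2 3-chloro-2-methylprop-1-ene
Product: 3 rac-1-(furan-2-yl)-3-methylbut-3-en-1-ol
Conditions: Zn dust, sat. aq. NH4Cl/THF, 0 °C → rt
Reagents that add atoms: none
Why: Barbier allylation: zinc inserts into the allylic chloride in the aqueous medium and the methallylzinc adds to the non-enolisable aldehyde; the new carbinol centre needs no control because it is planarised in step 2.

Step 2
Reactants: 3 rac-1-(furan-2-yl)-3-methylbut-3-en-1-ol
Product: 5 rac-trans-4-hydroxy-5-(2-methylprop-2-en-1-yl)cyclopent-2-en-1-one, via 1,4-dihydroxypentadienyl cation 4 (not isolated)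
Conditions: ZnCl2, dioxane/H2O (1:1), pH 5–6, reflux
Reagents that add atoms: water, O
Why: ZnCl2 in hot water ionises the furyl carbinol to a furan-stabilised cation, water adds at the free furan α-carbon (the future C3), and the hemiacetal opens to the 1,4-dihydroxypentadienyl cation 4, which undergoes thermal conrotatory 4π electrocyclisation and tautomerises to the enone; this is the oxa-Piancatelli rearrangement, a Nazarov-type closure. The single carbocycle (C15–C1–C2–C3–C4) is closed by the new C3–C4 bond in the 4π-conrotatory mode. Both new stereocentres (C3 carbinol and C4) arise in that closure: the cation reacts from its out,out geometry, so conrotation should place the hydroxyl and the methallyl group trans, and the product is racemic. The step needs water capture at the furan α-carbon to outrun proton loss from the cation (toward a furyl diene), hydration of the 1,1-disubstituted alkene and drift of the product to the 2-substituted enone; the CH2 spacer keeps the alkene out of conjugation with the cation, the weakly acidic medium should leave the isobutenyl group untouched, and heating is stopped at full conversion.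

Step 3
Reactants: 5 rac-trans-4-hydroxy-5-(2-methylprop-2-en-1-yl)cyclopent-2-en-1-one
Product: 6 (1R,5S)-5-(2-methylprop-2-en-1-yl)-4-oxocyclopent-2-en-1-yl acetate
Conditions: lipase from Burkholderia cepacia (Amano PS, immobilised), vinyl acetate, MTBE, 30 °C, stopped near half conversion
Reagents that add atoms: vinyl acetate, CC(=O)OC=C
Why: Lipase-catalysed kinetic resolution by irreversible transesterification should acylate the (4R,5S)-alcohol and leave the (4S,5R)-alcohol, which is removed by chromatography; this fixes the absolute configuration of C3 and C4.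

Step 4
Reactants: 6 (1R,5S)-5-(2-methylprop-2-en-1-yl)-4-oxocyclopent-2-en-1-yl acetate
Product: 7 (4R,5S)-4-hydroxy-5-(2-methylprop-2-en-1-yl)cyclopent-2-en-1-one
Conditions: lipase from Burkholderia cepacia (Amano PS), n-BuOH, MTBE, 40 °C
Reagents that add atoms: none
Why: Enzymatic alcoholysis transfers the acetyl group to n-butanol under neutral, anhydrous conditions, with the same enantiomer preference, so the base-labile β-hydroxy enone is freed without C4 epimerisation or drift to the 2-substituted enone.

Step 5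
Reactants: 7 (4R,5S)-4-hydroxy-5-(2-methylprop-2-en-1-yl)cyclopent-2-en-1-one
Product: 9 (4S,5S)-4-hydroxy-5-(2-methylprop-2-en-1-yl)cyclopent-2-en-1-one, via cis-formate ester 8 (not isolated)
Conditions: HCO2H, PPh3, DIAD, THF, −20 → 0 °C; concentrate; MeOH, neutral Al2O3, 0 °C → rt
Reagents that add atoms: formic acid, O=CO
Why: Mitsunobu reaction: the C3 oxyphosphonium is displaced by the small formate nucleophile in an SN2 step with inversion, giving the cis C3–O/C4-alkyl relationship, and the very labile formate is then methanolysed without base.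

Step 6
Reactants: 9 (4S,5S)-4-hydroxy-5-(2-methylprop-2-en-1-yl)cyclopent-2-en-1-one
Product: 10 (4S,5S)-4-[(tert-butyldimethylsilyl)oxy]-5-(2-methylprop-2-en-1-yl)cyclopent-2-en-1-one
Conditions: TBSCl, imidazole, DMF, 0 °C → rt
Reagents that add atoms: tert-butyldimethylsilyl chloride, CC(C)(C)[Si](C)(C)Cl
Why: Standard silylation of a secondary alcohol; a silyl ether is chosen because an acyloxy group γ to the enone would be lost under cuprate conditions and because the bulky group steers step 7.

Step 7
Reactants: 10 (4S,5S)-4-[(tert-butyldimethylsilyl)oxy]-5-(2-methylprop-2-en-1-yl)cyclopent-2-en-1-one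
Product: 11 (3R,4S,5S)-4-[(tert-butyldimethylsilyl)oxy]-3-methyl-5-(2-methylprop-2-en-1-yl)cyclopentan-1-one
Conditions: Me2CuLi (from MeLi, CuI), Et2O, −78 °C; sat. aq. NH4Cl, −78 °C
Reagents that add atoms: methyllithium, [Li]C (used as lithium dimethylcuprate, [Li+].C[Cu-]C)
Why: Conjugate addition of the Gilman cuprate at C2 should occur anti to the C3 silyloxy group and the cis C4 side chain, setting C2 with methyl trans to C3–O; cold protonation of the enolate avoids β-elimination of the silyloxy group.

Step 8
Reactants: 12 methyl 2,2-dimethyl-3-oxobutanoate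
Product: 13 methyl 2-methyl-2-(2-methyl-1,3-dioxolan-2-yl)propanoate
Conditions: (Me3SiOCH2)2, Me3SiOTf (cat.), CH2Cl2, −78 → 0 °C
Reagents that add atoms: 1,2-bis(trimethylsilyloxy)ethane, C[Si](C)(C)OCCO[Si](C)(C)C
Why: Noyori ketalisation masks the hindered C9 ketone without transesterifying the ester, so that it survives the later hydride and organolithium steps.

Step 9
Reactants: 13 methyl 2-methyl-2-(2-methyl-1,3-dioxolan-2-yl)propanoate
Product: 14 2-methyl-2-(2-methyl-1,3-dioxolan-2-yl)propan-1-ol
Conditions: LiAlH4, THF, 0 °C; H2O, aq. NaOH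
Reagents that add atoms: none
Why: Hydride reduction of the neopentyl ester to the primary alcohol; the ketal is inert.

Step 10
Reactants: 14 2-methyl-2-(2-methyl-1,3-dioxolan-2-yl)propan-1-ol
Product: 15 2-methyl-2-(2-methyl-1,3-dioxolan-2-yl)propanal
Conditions: Dess–Martin periodinane, NaHCO3, CH2Cl2, rt
Reagents that add atoms: none
Why: Dess–Martin oxidation under buffered conditions gives the non-enolisable C11 aldehyde and spares the ketal.

Step 11
Reactants: 16 methyl (R)-3-hydroxy-2-methylpropanoate
Product: 17 methyl (R)-3-[(diisopropylcarbamoyl)oxy]-2-methylpropanoate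
Conditions: iPr2NCOCl, Et3N, 4-dimethylaminopyridine (cat.), CH2Cl2, reflux
Reagents that add atoms: N,N-diisopropylcarbamoyl chloride, CC(C)N(C(C)C)C(Cl)=O
Why: O-Carbamoylation of the primary alcohol installs the group that later directs α-lithiation at C14; amine base at moderate temperature should leave the C13 stereocentre of the Roche ester untouched.

Step 12
Reactants: 17 methyl (R)-3-[(diisopropylcarbamoyl)oxy]-2-methylpropanoate
Product: 18 (S)-3-hydroxy-2-methylpropyl N,N-diisopropylcarbamate
Conditions: LiBH4, THF, 0 °C → rt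
Reagents that add atoms: none
Why: LiBH4 reduces the methyl ester chemoselectively to the C12 alcohol (the hindered carbamate is inert and does not migrate); the descriptor changes only through priorities.

Step 13
Reactants: 18 (S)-3-hydroxy-2-methylpropyl N,N-diisopropylcarbamate
Product: 19 (R)-2-methyl-3-[(1-phenyl-1H-tetrazol-5-yl)sulfanyl]propyl N,N-diisopropylcarbamate
Conditions: 1-phenyl-1H-tetrazole-5-thiol, PPh3, DIAD, THF, 0 °C → rt
Reagents that add atoms: 1-phenyl-1H-tetrazole-5-thiol, Sc1nnnn1-c1ccccc1
Why: Mitsunobu thioetherification of the primary alcohol with the acidic heteroaryl thiol.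

Step 14
Reactants: 19 (R)-2-methyl-3-[(1-phenyl-1H-tetrazol-5-yl)sulfanyl]propyl N,N-diisopropylcarbamate
Product: 20 (R)-2-methyl-3-[(1-phenyl-1H-tetrazol-5-yl)sulfonyl]propyl N,N-diisopropylcarbamate
Conditions: (NH4)6Mo7O24·4H2O (cat.), 30% aq. H2O2, EtOH, 0 °C → rt
Reagents that add atoms: hydrogen peroxide, OO
Why: Molybdate-catalysed peroxide oxidation of the sulfide to the sulfone; carbamate and stereocentre are unaffected.

Step 15
Reactants: 20 (R)-2-methyl-3-[(1-phenyl-1H-tetrazol-5-yl)sulfonyl]propyl N,N-diisopropylcarbamate; 15 2-methyl-2-(2-methyl-1,3-dioxolan-2-yl)propanal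
Product: 22 (S,E)-2,5-dimethyl-5-(2-methyl-1,3-dioxolan-2-yl)hex-3-en-1-yl N,N-diisopropylcarbamate, via potassium sulfonyl carbanion 21 (not isolated)
Conditions: KN(SiMe3)2, DME, −60 °C; then 15, −60 °C → rt; sat. aq. NH4Cl
Reagents that add atoms: none
Why: Julia–Kocienski olefination: the sulfonyl carbanion adds to the non-enolisable aldehyde, and Smiles rearrangement with loss of SO2 and tetrazolate should give the C11=C12 alkene E-selectively, as expected for phenyltetrazolyl sulfones with a potassium base in DME and a hindered aldehyde.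

Step 16
Reactants: 22 (S,E)-2,5-dimethyl-5-(2-methyl-1,3-dioxolan-2-yl)hex-3-en-1-yl N,N-diisopropylcarbamate; 11 (3R,4S,5S)-4-[(tert-butyldimethylsilyl)oxy]-3-methyl-5-(2-methylprop-2-en-1-yl)cyclopentan-1-one
Product: 24 C15 tertiary alcohol with the C14 carbamate side chain (2R,3S,4S,13S,14R,15R; 3-OTBS, C9 ketal, C4 methallyl), via lithiated carbamate 23 (not isolated)
Conditions: s-BuLi, (−)-sparteine, Et2O, −78 °C; then 11, −78 °C; MeOH, sat. aq. NH4Cl
Reagents that add atoms: none
Why: Hoppe asymmetric deprotonation removes the pro-S hydrogen of the carbamate-activated C14H2, and the configurationally stable organolithium adds to the ketone with retention (14R), on the face anti to the C4 methallyl and C3 silyloxy groups (15R, new C–C bond cis to the C2 methyl).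

Step 17
Reactants: 24 C15 tertiary alcohol with the C14 carbamate side chain
Product: 25 C14,C15-diol (2R,3S,4S,13S,14R,15R; 3-OTBS, C9 ketal, C4 methallyl)
Conditions: LiAlH4, THF, 0 °C → reflux; H2O, aq. NaOH
Reagents that add atoms: none
Why: LiAlH4 cleaves the N,N-diisopropylcarbamate (assisted by the neighbouring C15 alkoxide) to the C14 alcohol; silyl ether, ketal and both alkenes are inert to hydride.

Step 18
Reactants: 25 C14,C15-diol
Product: 26 C14,C15-diacetate (3-OTBS, C9 ketal, C4 methallyl)
Conditions: Ac2O, 4-dimethylaminopyridine, Et3N, ClCH2CH2Cl, 60 °C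
Reagents that add atoms: acetic anhydride, CC(=O)OC(C)=O
Why: Steglich-type nucleophilic catalysis should esterify the secondary C14 alcohol quickly and, on heating with excess reagent, the tertiary C15 alcohol.

Step 19
Reactants: 26 C14,C15-diacetate (3-OTBS, C9 ketal)
Product: 27 C14,C15-diacetate with free C3–OH and free C9 ketone
Conditions: 48% aq. HF, MeCN, 0 °C → rt
Reagents that add atoms: water, O
Why: Aqueous HF cleaves the Si–O bond and, as an aqueous acid, should hydrolyse the crowded ketal of the α-quaternary ketone in the same operation; acetates and both alkenes tolerate the mild acid.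

Step 20
Reactants: 27 C14,C15-diacetate with free C3–OH and free C9 ketone
Product: 28 3-O-benzoyl-14,15-di-O-acetyl compound with C4 methallyl group
Conditions: BzCl, pyridine, 4-dimethylaminopyridine (cat.), CH2Cl2, 0 °C → rt
Reagents that add atoms: benzoyl chloride, O=C(Cl)c1ccccc1
Why: Acylation of the only free hydroxyl (C3) under nucleophilic catalysis; the methyl ketone and the tertiary acetate do not react.

Step 21
Reactants: 28 3-O-benzoyl-14,15-di-O-acetyl compound with C4 methallyl group
Product: 29 3-O-benzoyl-14,15-di-O-acetyl compound with C4 2-methylprop-1-enyl group (C5=C6)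
Conditions: [N,N′-bis(3,5-di-tert-butylsalicylidene)cyclohexane-1,2-diaminato]CoCl (C36H52ClCoN2O2, trivalent cobalt, cat.), PhSiH3 (cat.), benzene, rt
Reagents that add atoms: none
Why: Cobalt-hydride hydrogen-atom-transfer isomerisation: reversible H-atom transfer to the 1,1-disubstituted alkene gives the tertiary C6 radical, and H-atom loss from C5 should deliver the thermodynamically favoured trisubstituted alkene, while the hindered 1,2-disubstituted C11=C12 alkene is a much poorer H-atom acceptor.

Step 22
Reactants: 29 3-O-benzoyl-14,15-di-O-acetyl compound with C4 2-methylprop-1-enyl group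
Product: 31 CNP0489076.1 (target; 2R,3S,4S,13S,14R,15R; 5E,11E), via E-allylic alcohol 30 (not isolated)
Conditions: SeO2 (cat.), t-BuOOH, CH2Cl2, rt; filter; MnO2, CH2Cl2, rt
Reagents that add atoms: selenium dioxide, O=[Se]=O (oxygen carrier); tert-butyl hydroperoxide, CC(C)(C)OO (terminal oxygen source)
Why: SeO2 allylic oxidation (ene reaction, then [2,3]-sigmatropic shift) should attack the more nucleophilic trisubstituted alkene at the methyl trans to C4, giving the E-allylic alcohol with some enal, and MnO2 completes the oxidation to the E-enal without touching esters or the ketone.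

## Compound list

1 | furfural | O=Cc1ccco1 | starting material
2 | 3-chloro-2-methylprop-1-ene | CC(=C)CCl | starting material
3 | rac-1-(furan-2-yl)-3-methylbut-3-en-1-ol | OC(CC(C)=C)c1ccco1 | intermediate
4 | 1,4-dihydroxypentadienyl cation (U-shaped, hydroxyl and methallyl termini out; one resonance form drawn) | O/C=C/C=C(\[CH+]CC(C)=C)O | intermediate
5 | rac-trans-4-hydroxy-5-(2-methylprop-2-en-1-yl)cyclopent-2-en-1-one (racemate; relative configuration drawn) | O=C1C=C[C@@H](O)[C@@H]1CC(C)=C | intermediate
6 | (1R,5S)-5-(2-methylprop-2-en-1-yl)-4-oxocyclopent-2-en-1-yl acetate | O=C1C=C[C@@H](OC(C)=O)[C@@H]1CC(C)=C | intermediate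
7 | (4R,5S)-4-hydroxy-5-(2-methylprop-2-en-1-yl)cyclopent-2-en-1-one (single enantiomer) | O=C1C=C[C@@H](O)[C@@H]1CC(C)=C | intermediate
8 | (1S,5S)-5-(2-methylprop-2-en-1-yl)-4-oxocyclopent-2-en-1-yl formate | O=C1C=C[C@H](OC=O)[C@@H]1CC(C)=C | intermediate
9 | (4S,5S)-4-hydroxy-5-(2-methylprop-2-en-1-yl)cyclopent-2-en-1-one | O=C1C=C[C@H](O)[C@@H]1CC(C)=C | intermediate
10 | (4S,5S)-4-[(tert-butyldimethylsilyl)oxy]-5-(2-methylprop-2-en-1-yl)cyclopent-2-en-1-one | O=C1C=C[C@H](O[Si](C)(C)C(C)(C)C)[C@@H]1CC(C)=C | intermediate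
11 | (3R,4S,5S)-4-[(tert-butyldimethylsilyl)oxy]-3-methyl-5-(2-methylprop-2-en-1-yl)cyclopentan-1-one | O=C1C[C@@H](C)[C@H](O[Si](C)(C)C(C)(C)C)[C@@H]1CC(C)=C | intermediate
12 | methyl 2,2-dimethyl-3-oxobutanoate | CC(=O)C(C)(C)C(=O)OC | starting material
13 | methyl 2-methyl-2-(2-methyl-1,3-dioxolan-2-yl)propanoate | COC(=O)C(C)(C)C1(C)OCCO1 | intermediate
14 | 2-methyl-2-(2-methyl-1,3-dioxolan-2-yl)propan-1-ol | OCC(C)(C)C1(C)OCCO1 | intermediate
15 | 2-methyl-2-(2-methyl-1,3-dioxolan-2-yl)propanal | O=CC(C)(C)C1(C)OCCO1 | intermediate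
16 | methyl (R)-3-hydroxy-2-methylpropanoate | C[C@H](CO)C(=O)OC | starting material
17 | methyl (R)-3-[(diisopropylcarbamoyl)oxy]-2-methylpropanoate | C[C@H](COC(=O)N(C(C)C)C(C)C)C(=O)OC | intermediate
18 | (S)-3-hydroxy-2-methylpropyl N,N-diisopropylcarbamate | C[C@H](COC(=O)N(C(C)C)C(C)C)CO | intermediate
19 | (R)-2-methyl-3-[(1-phenyl-1H-tetrazol-5-yl)sulfanyl]propyl N,N-diisopropylcarbamate | C[C@H](COC(=O)N(C(C)C)C(C)C)CSc1nnnn1-c1ccccc1 | intermediate
20 | (R)-2-methyl-3-[(1-phenyl-1H-tetrazol-5-yl)sulfonyl]propyl N,N-diisopropylcarbamate | C[C@H](COC(=O)N(C(C)C)C(C)C)CS(=O)(=O)c1nnnn1-c1ccccc1 | intermediate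
21 | potassium α-sulfonyl carbanion of 20 | [K+].C[C@H](COC(=O)N(C(C)C)C(C)C)[CH-]S(=O)(=O)c1nnnn1-c1ccccc1 | intermediate
22 | (S,E)-2,5-dimethyl-5-(2-methyl-1,3-dioxolan-2-yl)hex-3-en-1-yl N,N-diisopropylcarbamate | CC(C)N(C(C)C)C(=O)OC[C@@H](C)/C=C/C(C)(C)C1(C)OCCO1 | intermediate
23 | (1S,2S,E)-1-lithio derivative of 22 (lithium at C14 in place of the pro-S hydrogen; (−)-sparteine complex, ligand not drawn) | CC(C)N(C(C)C)C(=O)O[C@H]([C@@H](C)/C=C/C(C)(C)C1(C)OCCO1)[Li] | intermediate
24 | cyclopentanol with C15–OH and, on C15, the chain C14H(OC(O)N(iPr)2)–C13H(Me)–(E)-C12=C11–C10Me2–C9(dioxolane)–CH3; C2 Me, C3 OTBS, C4 2-methylprop-2-enyl (2R,3S,4S,13S,14R,15R) | CC(C)N(C(C)C)C(=O)O[C@H]([C@@H](C)/C=C/C(C)(C)C1(C)OCCO1)[C@@]2(O)C[C@@H](C)[C@H](O[Si](C)(C)C(C)(C)C)[C@@H]2CC(C)=C | intermediate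
25 | C14,C15-diol corresponding to 24 (2R,3S,4S,13S,14R,15R) | O[C@H]([C@@H](C)/C=C/C(C)(C)C1(C)OCCO1)[C@@]2(O)C[C@@H](C)[C@H](O[Si](C)(C)C(C)(C)C)[C@@H]2CC(C)=C | intermediate
26 | C14,C15-diacetate of 25 (3-OTBS, C9 ketal, C4 2-methylprop-2-enyl) | CC(=O)O[C@H]([C@@H](C)/C=C/C(C)(C)C1(C)OCCO1)[C@@]2(OC(C)=O)C[C@@H](C)[C@H](O[Si](C)(C)C(C)(C)C)[C@@H]2CC(C)=C | intermediate
27 | C14,C15-diacetate with free C3–OH and C9 methyl ketone (C4 2-methylprop-2-enyl) | CC(=O)O[C@H]([C@@H](C)/C=C/C(C)(C)C(C)=O)[C@@]1(OC(C)=O)C[C@@H](C)[C@H](O)[C@@H]1CC(C)=C | intermediate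
28 | 3-O-benzoyl-14,15-di-O-acetyl C9 ketone with C4 2-methylprop-2-enyl | CC(=O)O[C@H]([C@@H](C)/C=C/C(C)(C)C(C)=O)[C@@]1(OC(C)=O)C[C@@H](C)[C@H](OC(=O)c2ccccc2)[C@@H]1CC(C)=C | intermediate
29 | 3-O-benzoyl-14,15-di-O-acetyl C9 ketone with C4 2-methylprop-1-enyl (C5=C6) | CC(=O)O[C@H]([C@@H](C)/C=C/C(C)(C)C(C)=O)[C@@]1(OC(C)=O)C[C@@H](C)[C@H](OC(=O)c2ccccc2)[C@@H]1C=C(C)C | intermediate
30 | (5E)-C7 allylic alcohol of 29 (C4–CH=C(CH3)–CH2OH, CH2OH trans to C4) | CC(=O)O[C@H]([C@@H](C)/C=C/C(C)(C)C(C)=O)[C@@]1(OC(C)=O)C[C@@H](C)[C@H](OC(=O)c2ccccc2)[C@@H]1/C=C(\C)CO | intermediate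
31 | CNP0489076.1 (2R,3S,4S,13S,14R,15R; 5E,11E) | CC(=O)O[C@H]([C@@H](C)/C=C/C(C)(C)C(C)=O)[C@@]1(OC(C)=O)C[C@@H](C)[C@H](OC(=O)c2ccccc2)[C@@H]1/C=C(\C)C=O | target

## Step count and risks

Total: 22 steps. Longest linear sequence: 14 steps (steps 1–7, then 16–22, from furfural).

**Step 16 (carbamate anion addition).** Proton transfer from C1 or C4 of ketone 11 to the bulky, basic sparteine-bound organolithium (enolisation, then β-elimination of the C3 silyloxy group) may outrun carbonyl addition, and facial selectivity at C15 may erode. Fallback: starting from 22, the lithiation is run as before and the anion is quenched with Bu3SnCl (retention) to give the storable (1S)-α-tributylstannyl carbamate F1. Tin–lithium exchange (n-BuLi, Et2O/THF, −78 °C) regenerates the carbanion free of diamine, CeCl3 converts it into the weakly basic dichlorocerium reagent F2, and this adds to 11 to rejoin the route at 24.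

**Step 2 (oxa-Piancatelli).** Ionisation of the carbinol may lead to proton loss toward a conjugated furyl diene, the 1,1-disubstituted alkene may be hydrated or take part in the cation chemistry, and prolonged heating may move the product to the 2-substituted 4-hydroxycyclopentenone. Fallback (same C3–C4 bond, made by aldol closure instead of electrocyclisation): from 3, Barton–McCombie deoxygenation (NaH, CS2, MeI to the S-methyl xanthate F3; then Bu3SnH, azobisisobutyronitrile, toluene, 80 °C) gives 2-(3-methylbut-3-en-1-yl)furan F4. Singlet oxygen (O2, 5,10,15,20-tetraphenylporphyrin, hν, CH2Cl2, −78 °C; then Me2S) opens the furan to (Z)-7-methyl-4-oxoocta-2,7-dienal F5. Its C5 enol closes onto the aldehyde in pH 7 phosphate buffer/dioxane (intramolecular aldol) and returns to the route at racemic 5.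

**Step 21 (alkene transposition).** The transposition may stop short (terminal alkene retained at equilibrium), or H-atom transfer to the C11=C12 alkene may move it toward C13. Fallback: from 28, SeO2 (cat.)/t-BuOOH oxidises the methallyl group at its ring-side CH2 (C5) to the secondary allylic alcohol F6 (C5 epimers). Ph3SiOReO3 (cat., Et2O, 0 °C) then shifts the hydroxyl to C7 through a chair-like [3,3] rearrangement of the perrhenate ester, forming the E-C5=C6 alkene and rejoining the route at 30; MnO2 as in the second stage of step 22 gives 31.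

## Further compounds

F1 | step 16 | (1S,2S,E)-2,5-dimethyl-5-(2-methyl-1,3-dioxolan-2-yl)-1-(tributylstannyl)hex-3-en-1-yl N,N-diisopropylcarbamate | CC(C)N(C(C)C)C(=O)O[C@H]([C@@H](C)/C=C/C(C)(C)C1(C)OCCO1)[Sn](CCCC)(CCCC)CCCC
F2 | step 16 | (1S,2S,E)-1-(dichlorocerio) derivative of 22 | CC(C)N(C(C)C)C(=O)O[C@H]([C@@H](C)/C=C/C(C)(C)C1(C)OCCO1)[Ce](Cl)Cl
F3 | step 2 | O-[1-(furan-2-yl)-3-methylbut-3-en-1-yl] S-methyl carbonodithioate (racemic) | CSC(=S)OC(CC(C)=C)c1ccco1
F4 | step 2 | 2-(3-methylbut-3-en-1-yl)furan | C=C(C)CCc1ccco1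
F5 | step 2 | (Z)-7-methyl-4-oxoocta-2,7-dienal | O=C/C=C\C(=O)CCC(C)=C
F6 | step 21 | C5-hydroxy derivative of 28 (C4–CH(OH)–C(CH3)=CH2, both C5 epimers) | CC(=O)O[C@H]([C@@H](C)/C=C/C(C)(C)C(C)=O)[C@@]1(OC(C)=O)C[C@@H](C)[C@H](OC(=O)c2ccccc2)[C@@H]1C(O)C(C)=C
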